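**Plan**

1. Retrosynthesis: the C2 alcohol goes back to the C2 ketone; C3 is then excised from ring B (cuts at C2–C3 and C3–C4), contracting the cyclohexenone to a cyclopentanone.
2. Enabling feature: in ring B the C2 oxygen, the C3=C4 double bond and the C18 lactone carbonyl form a γ-oxygenated α,β-unsaturated lactone. This is the dehydro homologue of a β-keto lactone in which C4 alone lies between the C2 ketone and C18, and such a 1,3-dicarbonyl unit accepts one carbon from a zinc carbenoid.
3. Further cuts: C2–C4 (Dieckmann), C12–C13 (furan acylation, ring C), C9–C11 (allylation), C1–C10 (Michael addition through a C19–O–C2 ester tether), C5–C10/C6–C7 (Diels–Alder, ring A).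
4. Forward order of rings: A (Diels–Alder), temporary δ-lactone (C1–C10), spiro γ-lactone E, C (Friedel–Crafts), five-membered B (Dieckmann), six-membered B (C3 insertion), then reduction at C2.
5. Stereochemistry: C5 from a catalytic enantioselective Diels–Alder; C10 relayed from C5 by the tether; C9 by allylation anti to the C10 side chain; C8 and C7 by protonation and hydride delivery from the open β face; C2 by axial hydride delivery; C1 and C4 under thermodynamic control.

Key step: step 20

Conventions: clerodane locants of the target are used throughout. Ring A = C5–C10; ring B = C1–C5 with C10; ring C = C1, C10, C9, C11, C12, C13, C16; furan D = C13–C16 with O; lactone E = C4, C5, C19, O, C18; C17 is on C8 and C20 on C9; β is the face of H-10. In the spiro names of 14–23, spiro positions 6, 7, 8, 9 are clerodane C10, C9, C8, C7.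

Assumption: the (S)-configured catalyst of step 3 is taken to deliver (S)-5 by the usual facial model for 2-substituted acroleins (its mirror image would be used if the sense proves opposite); C1 is carried as a mixture of epimers from 11 to 25 (SMILES leave it open) and is set under equilibrium in step 19.

**Route**

Step 1
Reactants: 1 tert-butyl 4-oxobutanoate
Product: 2 tert-butyl 3-formylbut-3-enoate
Conditions: aq. CH2O (37 %), pyrrolidine (10 mol %), EtCO2H (10 mol %), i-PrOH, 45 °C
Reagents that add atoms: formaldehyde, C=O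
Why: Amine-catalysed Mannich-type condensation with formaldehyde and elimination (α-methylenation of an aldehyde) acts only at the CH2 next to the formyl group, and the buffered medium should keep the β,γ-unsaturated ester out of conjugation.

Step 2
Reactants: 3 3-methylbut-3-en-2-one
Product: 4 2-methyl-3-(triisopropylsilyloxy)buta-1,3-diene
Conditions: i-Pr3SiOTf, Et3N, CH2Cl2, 0 °C
Reagents that add atoms: triisopropylsilyl trifluoromethanesulfonate, CC(C)[Si](OS(=O)(=O)C(F)(F)F)(C(C)C)C(C)C
Why: Soft enolisation of the methyl ketone (silyl enol ether formation) can occur only toward the methyl group and gives a 2-silyloxy diene whose bulky silyl group makes it robust toward the Lewis acid of step 3.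

Step 3
Reactants: 2 tert-butyl 3-formylbut-3-enoate; 4 2-methyl-3-(triisopropylsilyloxy)buta-1,3-diene
Product: 5 tert-butyl 2-[(1S)-1-formyl-3-methyl-4-(triisopropylsilyloxy)cyclohex-3-en-1-yl]acetate
Conditions: (S)-3,3-diphenyl-1-(2-methylphenyl)tetrahydropyrrolo[1,2-c][1,3,2]oxazaborole·HN(SO2CF3)2 (20 mol %), CH2Cl2, −78 → −40 °C
Reagents that add atoms: none
Why: Catalytic enantioselective Diels–Alder reaction of a 2-substituted acrolein with a 2-silyloxy diene: the silyloxy carbon ends up para to the formyl-bearing carbon (bonds C5–C10 and C6–C7), and the chiral boron Lewis acid bound to the formyl group shields one face of the enal, which sets the quaternary centre C5, the only source of absolute configuration in the route.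

Step 4
Reactants: 5 tert-butyl 2-[(1S)-1-formyl-3-methyl-4-(triisopropylsilyloxy)cyclohex-3-en-1-yl]acetate
Product: 6 tert-butyl 2-[(1R)-1-formyl-3-methyl-4-oxocyclohex-2-en-1-yl]acetate
Conditions: Pd(OAc)2 (1.1 equiv), MeCN, 40 °C
Reagents that add atoms: none
Why: Saegusa–Ito oxidation: the silyl enol ether gives a palladium enolate at C9, and β-hydride elimination toward the ring CH2 (C10) should give the conjugated 2-methyl enone, C5 being untouched (its descriptor changes only because priorities change).

Step 5
Reactants: 6 tert-butyl 2-[(1R)-1-formyl-3-methyl-4-oxocyclohex-2-en-1-yl]acetate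
Product: 7 tert-butyl 2-[(1R)-1-(hydroxymethyl)-3-methyl-4-oxocyclohex-2-en-1-yl]acetate
Conditions: NaBH4 (0.3 equiv), MeOH–CH2Cl2, −78 °C
Reagents that add atoms: none
Why: Chemoselective borohydride reduction: at low temperature an aldehyde is reduced far faster than a conjugated ketone, and the tert-butyl ester is slow to lactonise with the new alcohol.

Step 6
Reactants: 7 tert-butyl 2-[(1R)-1-(hydroxymethyl)-3-methyl-4-oxocyclohex-2-en-1-yl]acetate; 8 2-(furan-2-yl)acetic acid
Product: 9 [(1R)-1-(2-tert-butoxy-2-oxoethyl)-3-methyl-4-oxocyclohex-2-en-1-yl]methyl 2-(furan-2-yl)acetate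
Conditions: DCC, DMAP (10 mol %), CH2Cl2, 0 °C → rt
Reagents that add atoms: none
Why: Steglich esterification joins the acid to the hindered primary alcohol under neutral conditions that leave the enone and the tert-butyl ester alone.

Step 7
Reactants: 9 [(1R)-1-(2-tert-butoxy-2-oxoethyl)-3-methyl-4-oxocyclohex-2-en-1-yl]methyl 2-(furan-2-yl)acetate
Product: 11 cis-fused C2–O–C19 δ-lactone bearing the C8=C9 trimethylsilyl enol ether (C18 tert-butyl ester; H-10 β; C1 epimers), via ketene silyl acetal 10 (not isolated)
Conditions: LiN(SiMe3)2 (1.05 equiv), Me3SiCl (2 equiv), THF, −78 °C; then Me3SiOTf (10 mol %), CH2Cl2, −78 → −20 °C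
Reagents that add atoms: chlorotrimethylsilane, C[Si](C)(C)Cl
Why: Deprotonation at the most acidic site (the furylacetate CH2) with in situ silylation gives ketene silyl acetal 10, whose Lewis-acid-catalysed intramolecular Mukaiyama–Michael addition (6-exo-trig) can reach C10 only on the face carrying the C19 tether, so C1 ends up cis to C19 (H-10 β) and the silyl group moves to O8, fixing the enol ether at C8=C9.

Step 8
Reactants: 11 cis-fused δ-lactone silyl enol ether
Product: 12 cis-fused δ-lactone 8-ketone with 9β-allyl and 9α-methyl (C18 tert-butyl ester; C1 epimers)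
Conditions: allyl methyl carbonate, Pd2(dba)3 (2.5 mol %), Ph2PCH2CH2PPh2 (6 mol %), THF, 65 °C
Reagents that add atoms: allyl methyl carbonate, C=CCOC(=O)OC
Why: Tsuji allylation of a silyl enol ether (zerovalent palladium, π-allyl intermediate, methoxide from the carbonate releasing the enolate) alkylates C9 regiospecifically, and the allyl group enters from the convex β face, anti to the C10–C1 bond and to the α-oriented C19 methylene, which sets the quaternary centre C9 (C11 β, C20 α).

Step 9
Reactants: 12 cis-fused δ-lactone 8-ketone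
Product: 14 methyl 2-(furan-2-yl)-2-[7-allyl-7-methyl-3,8-dioxo-2-oxaspiro[4.5]decan-6-yl]acetate, via hydroxy diester 13 (not isolated)
Conditions: NaOMe (0.2 equiv), MeOH, 0 °C → rt; then CF3CO2H, CH2Cl2, 0 °C
Reagents that add atoms: methanol, CO
Why: Base-catalysed transesterification opens the δ-lactone to the C2 methyl ester and the C19 alcohol 13, and acid then removes the tert-butyl group and closes the spiro γ-lactone between C19–O and C18 (lactonisation favoured by the quaternary C5), which puts the lactone where the target has it and frees C2 for the Dieckmann step.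

Step 10
Reactants: 14 spiro-lactone 8-ketone
Product: 15 methyl 2-(furan-2-yl)-2-[7-allyl-7-methyl-8-methylidene-3-oxo-2-oxaspiro[4.5]decan-6-yl]acetate
Conditions: Zn, CH2Br2, TiCl4, THF, 0 °C → rt
Reagents that add atoms: dibromomethane, BrCBr
Why: Takai–Lombardo methylenation: the non-basic zinc/titanium methylene reagent converts the hindered C8 ketone into the exocyclic alkene without enolising C1 and without touching the ester, the lactone or the furan.

Step 11
Reactants: 15 8-methylidene spiro-lactone
Product: 16 methyl 2-(furan-2-yl)-2-[7-allyl-9-hydroxy-7-methyl-8-methylidene-3-oxo-2-oxaspiro[4.5]decan-6-yl]acetate (C7 alcohol of either configuration)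
Conditions: SeO2 (0.5 equiv), t-BuOOH (3 equiv), CH2Cl2, rt
Reagents that add atoms: selenium dioxide, O=[Se]=O; tert-butyl hydroperoxide, CC(C)(C)OO
Why: Selenium dioxide allylic oxidation (ene reaction, then [2,3]-sigmatropic shift) hydroxylates C7, the only allylic CH2 of the 1,1-disubstituted alkene since C9 is quaternary, while the monosubstituted allyl group reacts much more slowly; the C7 configuration is irrelevant because it is oxidised next.

Step 12
Reactants: 16 C7 allylic alcohol
Product: 17 methyl 2-(furan-2-yl)-2-[7-allyl-7-methyl-8-methylidene-3,9-dioxo-2-oxaspiro[4.5]decan-6-yl]acetate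
Conditions: Dess–Martin periodinane, NaHCO3, CH2Cl2, 0 °C → rt
Reagents that add atoms: none
Why: Dess–Martin oxidation of the secondary allylic alcohol gives the α-methylene ketone under buffered, non-enolising conditions.

Step 13
Reactants: 17 α-methylene ketone
Product: 18 methyl 2-(furan-2-yl)-2-[7-allyl-7,8-dimethyl-3,9-dioxo-2-oxaspiro[4.5]decan-6-yl]acetate (7-ketone, 8α-methyl)
Conditions: LiBH(s-Bu)3 (1.1 equiv), THF, −78 °C; aq. NH4Cl
Reagents that add atoms: none
Why: Conjugate (1,4) hydride reduction of an α-methylene ketone by a trialkylborohydride spares the isolated allyl group, and protonation of the enolate along the axial β direction (the α face carries the axial C20 methyl) places the C17 methyl equatorial (8α), which is also the thermodynamically preferred position next to the ketone.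

Step 14
Reactants: 18 7-ketone
Product: 19 methyl 2-(furan-2-yl)-2-[7-allyl-9-hydroxy-7,8-dimethyl-3-oxo-2-oxaspiro[4.5]decan-6-yl]acetate (7α-alcohol)
Conditions: LiBH(s-Bu)3 (1.5 equiv), THF, −78 °C; aq. NH4Cl
Reagents that add atoms: none
Why: Diastereoselective ketone reduction with a bulky hydride: the axial (α) approach to C7 is closed by the syn-axial C19 methylene and C20 methyl, so hydride arrives equatorially from the β face and gives the axial 7α-alcohol, esters and lactone being inert at −78 °C.

Step 15
Reactants: 19 7α-alcohol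
Product: 20 methyl 2-(furan-2-yl)-2-[9-acetoxy-7-allyl-7,8-dimethyl-3-oxo-2-oxaspiro[4.5]decan-6-yl]acetate (7α-acetate)
Conditions: Ac2O, DMAP, pyridine, 50 °C
Reagents that add atoms: acetic anhydride, CC(=O)OC(C)=O
Why: DMAP-catalysed acylation is forced onto the hindered axial alcohol, and the resulting acetate is shielded on both sides by syn-axial carbons, which should let it survive the alkoxide of step 19.

Step 16
Reactants: 20 7α-acetate
Product: 22 methyl 2-(furan-2-yl)-2-[9-acetoxy-7,8-dimethyl-3-oxo-7-(2-oxoethyl)-2-oxaspiro[4.5]decan-6-yl]acetate, via diol 21 (not isolated)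
Conditions: OsO4 (2 mol %), NaIO4 (4 equiv), 2,6-lutidine, dioxane–H2O, rt
Reagents that add atoms: osmium tetroxide, O=[Os](=O)(=O)=O; sodium periodate, [Na+].[O-]I(=O)(=O)=O
Why: Lemieux–Johnson oxidation (catalytic dihydroxylation, then periodate glycol cleavage) shortens the allyl group, the only alkene left, to the C11–C12 aldehyde, the unhindered terminal alkene being expected to react ahead of the furan.

Step 17
Reactants: 22 C12 aldehyde
Product: 23 2-[9-acetoxy-6-[1-(furan-2-yl)-2-methoxy-2-oxoethyl]-7,8-dimethyl-3-oxo-2-oxaspiro[4.5]decan-7-yl]acetic acid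
Conditions: NaClO2, NaH2PO4, 2-methyl-2-butene, t-BuOH–H2O, 0 °C → rt
Reagents that add atoms: sodium chlorite, [Na+].[O-]Cl=O
Why: Pinnick oxidation converts the aldehyde into the acid, the alkene scavenger removing hypochlorous acid before it can attack the furan.

Step 18
Reactants: 23 C12 acid
Product: 25 tetracyclic keto ester with rings A, C, D and spiro-lactone E (methyl ester on C1; 7α-acetate; C1 epimers), via mixed anhydride 24 (not isolated)
Conditions: (CF3CO)2O (3 equiv), CH2Cl2, 0 °C → rt
Reagents that add atoms: none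
Why: Intramolecular Friedel–Crafts acylation of the furan through the mixed trifluoroacetic anhydride: the C11–C12 arm on C9 can reach only the furan β-carbon C13, which closes the seven-membered ring C and installs the C12 ketone, the ester, lactone and acetate being inert.

Step 19
Reactants: 25 tetracyclic keto ester
Product: 26 3-nor β-keto lactone with cyclopentanone ring B (7α-acetate; H-1 α, H-4 β, H-10 β)
Conditions: NaOMe (3 equiv), MeOH–THF, 50 °C; AcOH
Reagents that add atoms: none
Why: Dieckmann condensation under equilibrating alkoxide conditions: the C4 enolate of the lactone attacks the C2 methyl ester (5-exo-trig) and the system drains into the one product whose C4–H lies between two carbonyls; this closes the trans-fused ring B, forces the cis lactone fusion (H-4 β) and leaves C1 in its thermodynamic configuration, while condensations of the C11 or C1 enolates would give bridged or non-enolisable products that cannot persist.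

Step 20
Reactants: 26 3-nor β-keto lactone; 27 diiodomethane
Product: 30 2-oxo enone lactone (2-dehydro target), via zinc enolate 28 (not isolated), via 4-iodo lactone 29 (not isolated)
Conditions: Et2Zn (5 equiv), CH2I2 (5 equiv), CH2Cl2, 0 °C → rt; I2 (6 equiv), 0 °C; DBU (10 equiv), 0 °C → rt
Reagents that add atoms: diiodomethane (27), ICI
Why: Et2Zn deprotonates C4–H between the C2 ketone and the C18 lactone carbonyl, the zinc enolate is cyclopropanated across C2=C4 by EtZnCH2I, and the donor–acceptor cyclopropoxide opens at the former C2–C4 bond to the C4 zinc enolate 28 of the six-membered γ-keto lactone, so the new carbon C3 sits between C2 and C4. Iodine then iodinates C4 (29) and DBU removes HI through the C3 enolate, the only direction open because C5 is quaternary. The closest known reaction is the zinc-carbenoid chain extension of β-keto esters to γ-keto esters, including one-carbon ring expansion of cyclic β-keto esters, with iodine/amine work-up to γ-keto-α,β-unsaturated esters. Ring B is re-formed as a six-membered ring by 3-exo-trig closure of the carbenoid carbon onto the enolate followed by fragmentation, a net 1,2-acyl shift from C4 to the new CH2. No stereocentre is created, since C4 becomes sp2 and C1 stays in its thermodynamic configuration next to the ketone. The step needs chemoselectivity for the β-dicarbonyl over the C12 furyl ketone, the acetate and the furan; this rests on the far higher acidity of C4–H, the only position that forms a zinc enolate with Et2Zn, and on the low reactivity of furans toward zinc carbenoids.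

Step 21
Reactants: 30 2-oxo enone lactone
Product: 31 target (7α-acetoxy-2α-hydroxy compound)
Conditions: NaBH4, CeCl3·7H2O, MeOH, −78 °C
Reagents that add atoms: none
Why: Luche reduction: cerium-assisted 1,2-delivery of hydride to the enone carbonyl C2 along the axial β direction (past the small axial H-10) gives the equatorial 2α-alcohol, while the hindered furan-conjugated C12 ketone, the lactone and the acetate are left.

**Compound list**

1 | tert-butyl 4-oxobutanoate | O=CCCC(=O)OC(C)(C)C | starting material
2 | tert-butyl 3-formylbut-3-enoate | C=C(C=O)CC(=O)OC(C)(C)C | intermediate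
3 | 3-methylbut-3-en-2-one | CC(=O)C(C)=C | starting material
4 | 2-methyl-3-(triisopropylsilyloxy)buta-1,3-diene | C=C(C)C(=C)O[Si](C(C)C)(C(C)C)C(C)C | intermediate
5 | tert-butyl 2-[(1S)-1-formyl-3-methyl-4-(triisopropylsilyloxy)cyclohex-3-en-1-yl]acetate | O=C[C@@]1(CC(=O)OC(C)(C)C)CCC(O[Si](C(C)C)(C(C)C)C(C)C)=C(C)C1 | intermediate
6 | tert-butyl 2-[(1R)-1-formyl-3-methyl-4-oxocyclohex-2-en-1-yl]acetate | O=C[C@@]1(CC(=O)OC(C)(C)C)CCC(=O)C(C)=C1 | intermediate
7 | tert-butyl 2-[(1R)-1-(hydroxymethyl)-3-methyl-4-oxocyclohex-2-en-1-yl]acetate | OC[C@@]1(CC(=O)OC(C)(C)C)CCC(=O)C(C)=C1 | intermediate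
8 | 2-(furan-2-yl)acetic acid | OC(=O)Cc1ccco1 | starting material
9 | [(1R)-1-(2-tert-butoxy-2-oxoethyl)-3-methyl-4-oxocyclohex-2-en-1-yl]methyl 2-(furan-2-yl)acetate | O=C(Cc1ccco1)OC[C@@]1(CC(=O)OC(C)(C)C)CCC(=O)C(C)=C1 | intermediate
10 | ketene trimethylsilyl acetal of the furylacetate ester 9 (not isolated) | C[Si](C)(C)OC(=Cc1ccco1)OC[C@@]1(CC(=O)OC(C)(C)C)CCC(=O)C(C)=C1 | intermediate
11 | cis-fused C2–O–C19 δ-lactone with C1–C10 bond and C8=C9 trimethylsilyl enol ether; C18 tert-butyl ester; H-10 β; C1 epimers | O=C1OC[C@@]2(CC(=O)OC(C)(C)C)CCC(O[Si](C)(C)C)=C(C)[C@H]2C1c1ccco1 | intermediate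
12 | cis-fused δ-lactone 8-ketone, 9β-allyl, 9α-methyl; C18 tert-butyl ester; C1 epimers | O=C1OC[C@@]2(CC(=O)OC(C)(C)C)CCC(=O)[C@](C)(CC=C)[C@H]2C1c1ccco1 | intermediate
13 | methyl 2-(furan-2-yl)-2-[2-allyl-6-(2-tert-butoxy-2-oxoethyl)-6-(hydroxymethyl)-2-methyl-3-oxocyclohexyl]acetate (not isolated) | COC(=O)C(c1ccco1)[C@@H]1[C@@](C)(CC=C)C(=O)CC[C@@]1(CO)CC(=O)OC(C)(C)C | intermediate
14 | methyl 2-(furan-2-yl)-2-[7-allyl-7-methyl-3,8-dioxo-2-oxaspiro[4.5]decan-6-yl]acetate | COC(=O)C(c1ccco1)[C@@H]1[C@@](C)(CC=C)C(=O)CC[C@@]12CC(=O)OC2 | intermediate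
15 | methyl 2-(furan-2-yl)-2-[7-allyl-7-methyl-8-methylidene-3-oxo-2-oxaspiro[4.5]decan-6-yl]acetate | COC(=O)C(c1ccco1)[C@@H]1[C@@](C)(CC=C)C(=C)CC[C@@]12CC(=O)OC2 | intermediate
16 | methyl 2-(furan-2-yl)-2-[7-allyl-9-hydroxy-7-methyl-8-methylidene-3-oxo-2-oxaspiro[4.5]decan-6-yl]acetate (C7 epimers) | COC(=O)C(c1ccco1)[C@@H]1[C@@](C)(CC=C)C(=C)C(O)C[C@@]12CC(=O)OC2 | intermediate
17 | methyl 2-(furan-2-yl)-2-[7-allyl-7-methyl-8-methylidene-3,9-dioxo-2-oxaspiro[4.5]decan-6-yl]acetate | COC(=O)C(c1ccco1)[C@@H]1[C@@](C)(CC=C)C(=C)C(=O)C[C@@]12CC(=O)OC2 | intermediate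
18 | methyl 2-(furan-2-yl)-2-[7-allyl-7,8-dimethyl-3,9-dioxo-2-oxaspiro[4.5]decan-6-yl]acetate (8α-methyl) | COC(=O)C(c1ccco1)[C@@H]1[C@@](C)(CC=C)[C@H](C)C(=O)C[C@@]12CC(=O)OC2 | intermediate
19 | methyl 2-(furan-2-yl)-2-[7-allyl-9-hydroxy-7,8-dimethyl-3-oxo-2-oxaspiro[4.5]decan-6-yl]acetate (7α-alcohol) | COC(=O)C(c1ccco1)[C@@H]1[C@@](C)(CC=C)[C@H](C)[C@H](O)C[C@@]12CC(=O)OC2 | intermediate
20 | methyl 2-(furan-2-yl)-2-[9-acetoxy-7-allyl-7,8-dimethyl-3-oxo-2-oxaspiro[4.5]decan-6-yl]acetate (7α-acetate) | COC(=O)C(c1ccco1)[C@@H]1[C@@](C)(CC=C)[C@H](C)[C@H](OC(C)=O)C[C@@]12CC(=O)OC2 | intermediate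
21 | methyl 2-(furan-2-yl)-2-[9-acetoxy-7-(2,3-dihydroxypropyl)-7,8-dimethyl-3-oxo-2-oxaspiro[4.5]decan-6-yl]acetate (not isolated) | COC(=O)C(c1ccco1)[C@@H]1[C@@](C)(CC(O)CO)[C@H](C)[C@H](OC(C)=O)C[C@@]12CC(=O)OC2 | intermediate
22 | methyl 2-(furan-2-yl)-2-[9-acetoxy-7,8-dimethyl-3-oxo-7-(2-oxoethyl)-2-oxaspiro[4.5]decan-6-yl]acetate | COC(=O)C(c1ccco1)[C@@H]1[C@@](C)(CC=O)[C@H](C)[C@H](OC(C)=O)C[C@@]12CC(=O)OC2 | intermediate
23 | 2-[9-acetoxy-6-[1-(furan-2-yl)-2-methoxy-2-oxoethyl]-7,8-dimethyl-3-oxo-2-oxaspiro[4.5]decan-7-yl]acetic acid | COC(=O)C(c1ccco1)[C@@H]1[C@@](C)(CC(=O)O)[C@H](C)[C@H](OC(C)=O)C[C@@]12CC(=O)OC2 | intermediate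
24 | mixed anhydride of 23 with trifluoroacetic acid (not isolated) | COC(=O)C(c1ccco1)[C@@H]1[C@@](C)(CC(=O)OC(=O)C(F)(F)F)[C@H](C)[C@H](OC(C)=O)C[C@@]12CC(=O)OC2 | intermediate
25 | tetracyclic keto ester: furan-fused cycloheptanone C on ring A, spiro γ-lactone E at C5, methyl ester on C1 (C1 epimers), 7α-acetate | COC(=O)C1c2occc2C(=O)C[C@@]2(C)[C@H](C)[C@H](OC(C)=O)C[C@@]3(CC(=O)OC3)[C@H]12 | intermediate
26 | 3-nor β-keto lactone: cyclopentanone ring B (C2 ketone) cis-fused to lactone E, 7α-acetate, 12-ketone | CC(=O)O[C@@H]1C[C@@]23COC(=O)[C@@H]2C(=O)[C@H]2c4occc4C(=O)C[C@@](C)([C@@H]1C)[C@@H]23 | intermediate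
27 | diiodomethane | ICI | starting material
28 | ethylzinc enolate (at C18–O) of the ring-expanded 2-oxo lactone (not isolated) | CC(=O)O[C@@H]1C[C@@]23COC(O[Zn]CC)=C2CC(=O)[C@H]2c4occc4C(=O)C[C@@](C)([C@@H]1C)[C@@H]23 | intermediate
29 | 4-iodo 2-oxo lactone with six-membered ring B (not isolated) | CC(=O)O[C@@H]1C[C@@]23COC(=O)C2(I)CC(=O)[C@H]2c4occc4C(=O)C[C@@](C)([C@@H]1C)[C@@H]23 | intermediate
30 | 2-oxo enone lactone (2-dehydro target) | CC(=O)O[C@@H]1C[C@@]23COC(=O)C2=CC(=O)[C@H]2c4occc4C(=O)C[C@@](C)([C@@H]1C)[C@@H]23 | intermediate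
31 | CNP0182929.1 (7α-acetoxy-2α-hydroxy-12-oxo compound) | CC(=O)O[C@@H]1C[C@@]23COC(=O)C2=C[C@H](O)[C@H]2c4occc4C(=O)C[C@@](C)([C@@H]1C)[C@@H]23 | target

**Summary and risks**

Total step count: 21. Longest linear sequence: 20 steps (steps 1 and 3–21; step 2 prepares the diene).

Steps most likely to fail:

Step 20. The zinc enolate of 26 sits at the ring fusion of a strained bicyclic system and may resist cyclopropanation, the carbenoid may be diverted to O-alkylation or to the furan, or the C4 iodide may not eliminate cleanly. The fallback sets out from 26 and returns at 30 by a radical ring expansion. Alkylation of the sodium enolate of 26 at C4 with CH2Br2 (NaH, THF–HMPA) would give the 4-(bromomethyl) β-keto lactone F1. Bu3SnH/AIBN (benzene, 80 °C) then sets off the Dowd–Beckwith rearrangement (attack of the primary radical on the C2 carbonyl, opening of the cyclopropyloxy radical to the lactone-stabilised C4 radical) to the saturated six-membered 2-oxo lactone F2. Kinetic deprotonation at the C3 methylene (LiN(SiMe3)2, −78 °C), PhSeBr to the C3 selenide F3 and oxidation with H2O2 (syn-elimination toward C4) would deliver 30.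

Step 7. Proton transfer from the acidic C1–H to the newly formed ketone enolate, or failure of the silyl acetal to cyclise onto the hindered C10, would erase the regiochemical control over C9. The fallback sets out from 7 and returns at 14 without the tether. Compound 7 is silylated (t-BuMe2SiCl, imidazole) to the silyl ether F4. The trimethylsilyl ketene acetal F5 of commercial methyl 2-(furan-2-yl)acetate (LiN(SiMe3)2, Me3SiCl) is added to F4 in an intermolecular Mukaiyama–Michael reaction (Me3SiOTf cat., CH2Cl2, −78 °C) to give the C8 silyl enol ether F6 as a mixture at C10. Tsuji allylation as in step 8 gives the 9β-allyl ketone F7, and the isomer with the C1 side chain cis to C19 is separated. Wet CF3CO2H then removes the silyl ether and the tert-butyl ester and closes the lactone to 14. The price is the loss of facial control at C10.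

Step 19. Because C1–H is far more acidic than C4–H2, the ester that has to be attacked may sit as its enolate so that the condensation stalls, or methoxide may cleave the acetate before ring closure. The fallback sets out from 25 and returns at 26 by using the kinetically easy sense of closure and moving the carbonyl afterwards. With LiN(SiMe3)2 (THF, −78 → 0 °C) the C1 ester enolate of 25 should attack the lactone carbonyl and give, after work-up, the ring-B β-keto ester with a free C19 alcohol F8. Krapcho demethoxycarbonylation (LiCl, wet DMSO, 130 °C) leads to the hydroxy ketone F9. ClCO2Me/pyridine gives the C19 methyl carbonate F10, and NaH (THF) closes the lactone by intramolecular C-acylation at C4, the only mode that ends in an enolisable β-keto lactone, which is 26.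

Further compounds
F1 | step 20 | 4-(bromomethyl) derivative of the β-keto lactone 26 | CC(=O)O[C@@H]1C[C@@]23COC(=O)[C@]2(CBr)C(=O)[C@H]2c4occc4C(=O)C[C@@](C)([C@@H]1C)[C@@H]23
F2 | step 20 | saturated ring-expanded 2-oxo lactone (3,4-dihydro-30, H-4 β) | CC(=O)O[C@@H]1C[C@@]23COC(=O)[C@@H]2CC(=O)[C@H]2c4occc4C(=O)C[C@@](C)([C@@H]1C)[C@@H]23
F3 | step 20 | 3-(phenylselanyl) derivative of F2 | CC(=O)O[C@@H]1C[C@@]23COC(=O)[C@@H]2C([Se]c2ccccc2)C(=O)[C@H]2c4occc4C(=O)C[C@@](C)([C@@H]1C)[C@@H]23
F4 | step 7 | tert-butyldimethylsilyl ether of 7 | CC(C)(C)[Si](C)(C)OC[C@@]1(CC(=O)OC(C)(C)C)CCC(=O)C(C)=C1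
F5 | step 7 | trimethylsilyl ketene acetal of methyl 2-(furan-2-yl)acetate | COC(O[Si](C)(C)C)=Cc1ccco1
F6 | step 7 | intermolecular Mukaiyama–Michael adduct as C8 trimethylsilyl enol ether (wanted C10 epimer shown; C1 epimers) | COC(=O)C(c1ccco1)[C@@H]1C(C)=C(O[Si](C)(C)C)CC[C@@]1(CO[Si](C)(C)C(C)(C)C)CC(=O)OC(C)(C)C
F7 | step 7 | 9β-allyl 8-ketone with C19 silyl ether and C18 tert-butyl ester | COC(=O)C(c1ccco1)[C@@H]1[C@@](C)(CC=C)C(=O)CC[C@@]1(CO[Si](C)(C)C(C)(C)C)CC(=O)OC(C)(C)C
F8 | step 19 | ring-B β-keto ester (methyl ester on quaternary C1) with free C19 alcohol | CC(=O)O[C@@H]1C[C@@]2(CO)CC(=O)[C@@]3(C(=O)OC)c4occc4C(=O)C[C@@](C)([C@@H]1C)[C@H]23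
F9 | step 19 | ring-B ketone with free C19 alcohol | CC(=O)O[C@@H]1C[C@@]2(CO)CC(=O)[C@H]3c4occc4C(=O)C[C@@](C)([C@@H]1C)[C@H]23
F10 | step 19 | C19 methyl carbonate of F9 | CC(=O)O[C@@H]1C[C@@]2(COC(=O)OC)CC(=O)[C@H]3c4occc4C(=O)C[C@@](C)([C@@H]1C)[C@H]23
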